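**Retrosynthetic overview**

- Ring A (C4a, C5, C6, C7, C8, C8a) carries oxygen on C5 and on C7, on either side of an unsubstituted C6. This is the pattern of the lactone carbonyl, ring oxygen and C-methyl group of a 6-methyl-2-pyrone, so ring A is disconnected at C5–C6 (Claisen) and C5–O (lactone) back to a 7-methyl-8-prenylpyrano[4,3-b]pyran-4,5-dione.
- Ring C of that bicycle is disconnected at O1–C8a (ring closure) and C2–C3 (Baker–Venkataraman) to a 3-(MOM-oxyacetyl)-4-hydroxy-6-methyl-5-prenyl-2-pyrone and the ring B acid. The pyrone has a single hydroxyl, next to the prenyl-bearing carbon, so O1 can only end beside C8.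
- The pyrone comes from acetylacetone, prenyl bromide and CO2. Ring B comes from 3-bromo-4,5-dihydroxybenzaldehyde by MOM protection, Stille prenylation and oxidation.
- Order of ring formation: 2-pyrone, then ring C, then ring A out of the pyrone; the three MOM groups are removed last.

Key step: step 13

Remark: 3-bromo-4,5-dihydroxybenzaldehyde and tributyl(3-methylbut-2-en-1-yl)stannane are taken as purchasable; the target has no stereocentre, and the enolisable sp3 centres met on the way are carried as racemates.

**Route**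

Step 1
Reactants: 1 acetylacetone (pentane-2,4-dione); 2 prenyl bromide (1-bromo-3-methylbut-2-ene)
Product: 3 3-(3-methylbut-2-en-1-yl)pentane-2,4-dione
Conditions: K2CO3, acetone, 50 °C (1 in 1.5-fold excess)
Reagents that add atoms: none
Why: C-alkylation of the potassium enolate of a 1,3-diketone by a primary allylic bromide (SN2), with the excess of diketone holding back dialkylation.

Step 2
Reactants: 3 3-(3-methylbut-2-en-1-yl)pentane-2,4-dione
Product: 4 4-(3-methylbut-2-en-1-yl)-3,5-dioxohexanoic acid
Conditions: LiN(i-Pr)2 (2.2 equiv), THF, −78 to 0 °C; CO2, −78 °C; 1 M HCl, 0 °C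
Reagents that add atoms: carbon dioxide, O=C=O
Why: Dianion carboxylation of a 1,3-diketone, in which the second deprotonation takes place at a terminal methyl group and this more basic carbanion adds to CO2; the 3,5-dioxo acid is kept cold and used at once to avoid decarboxylation.

Step 3
Reactants: 4 4-(3-methylbut-2-en-1-yl)-3,5-dioxohexanoic acid
Product: 6 4-hydroxy-6-methyl-5-(3-methylbut-2-en-1-yl)-2H-pyran-2-one, via acyl imidazolide 5 (not isolated)
Conditions: CDI, THF, rt; dilute HCl work-up, 0 °C
Reagents that add atoms: none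
Why: Carbonyldiimidazole lactonisation of a 3,5-dioxo acid, in which the enol oxygen of the 5-ketone is acylated intramolecularly (6-exo-trig) and enolisation gives the 4-hydroxy-2-pyrone without the strong acid that would add the new hydroxyl to the prenyl group.

Step 4
Reactants: 7 methyl glycolate
Product: 8 methyl 2-(methoxymethoxy)acetate
Conditions: MOMCl, i-Pr2NEt, CH2Cl2, 0 °C to rt
Reagents that add atoms: chloromethyl methyl ether (MOMCl), COCCl
Why: O-alkylation of a primary alcohol by an α-chloro ether under amine base, the standard formation of a MOM acetal.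

Step 5
Reactants: 8 methyl 2-(methoxymethoxy)acetate
Product: 9 2-(methoxymethoxy)acetic acid
Conditions: LiOH, THF/H2O, 0 °C to rt; 1 M HCl to pH 3, 0 °C
Reagents that add atoms: lithium hydroxide, [Li+].[OH-]
Why: Ester saponification, to which the MOM acetal is inert, followed by brief cold acidification that an alkyl MOM ether tolerates.

Step 6
Reactants: 6 4-hydroxy-6-methyl-5-(3-methylbut-2-en-1-yl)-2H-pyran-2-one; 9 2-(methoxymethoxy)acetic acid
Product: 11 4-hydroxy-3-[2-(methoxymethoxy)acetyl]-6-methyl-5-(3-methylbut-2-en-1-yl)-2H-pyran-2-one, via pyran-4-yl ester 10 (not isolated)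
Conditions: DCC, DMAP, toluene, rt then 70 °C
Reagents that add atoms: none
Why: Steglich O-acylation of the vinylogous acid followed by DMAP-mediated O-to-C acyl migration (Fries-type shift) to C3, the only free nucleophilic carbon of the pyrone, a sequence well known for 4-hydroxy-6-methyl-2-pyrone and aliphatic acids.

Step 7
Reactants: 12 3-bromo-4,5-dihydroxybenzaldehyde
Product: 13 3-bromo-4,5-bis(methoxymethoxy)benzaldehyde
Conditions: MOMCl (3 equiv), i-Pr2NEt, CH2Cl2, 0 °C to rt
Reagents that add atoms: chloromethyl methyl ether (MOMCl), COCCl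
Why: Double MOM etherification of a catechol under amine base, which leaves the aldehyde and the aryl bromide untouched.

Step 8
Reactants: 13 3-bromo-4,5-bis(methoxymethoxy)benzaldehyde
Product: 14 3,4-bis(methoxymethoxy)-5-(3-methylbut-2-en-1-yl)benzaldehyde
Conditions: tributyl(3-methylbut-2-en-1-yl)stannane, Pd(PPh3)4 (5 mol %), DMF, 90 °C
Reagents that add atoms: tributyl(3-methylbut-2-en-1-yl)stannane, CCCC[Sn](CCCC)(CCCC)CC=C(C)C
Why: Migita–Kosugi–Stille coupling, in which zerovalent palladium inserts into the C–Br bond, the allyl group is transferred from tin and reductive elimination at the less substituted allyl terminus should give the linear prenyl arene, while the aldehyde does not add an allylstannane in the absence of a Lewis acid.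

Step 9
Reactants: 14 3,4-bis(methoxymethoxy)-5-(3-methylbut-2-en-1-yl)benzaldehyde
Product: 15 3,4-bis(methoxymethoxy)-5-(3-methylbut-2-en-1-yl)benzoic acid
Conditions: NaClO2, NaH2PO4, 2-methyl-2-butene (large excess), t-BuOH/H2O, rt
Reagents that add atoms: sodium chlorite, [Na+].[O-]Cl=O
Why: Pinnick oxidation of an aryl aldehyde, in which the excess 2-methyl-2-butene traps hypochlorous acid before it can reach the prenyl group and the phosphate buffer is mild enough for aryl MOM ethers.

Step 10
Reactants: 11 4-hydroxy-3-[2-(methoxymethoxy)acetyl]-6-methyl-5-(3-methylbut-2-en-1-yl)-2H-pyran-2-one; 15 3,4-bis(methoxymethoxy)-5-(3-methylbut-2-en-1-yl)benzoic acid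
Product: 16 3-[2-(methoxymethoxy)acetyl]-6-methyl-5-(3-methylbut-2-en-1-yl)-2-oxo-2H-pyran-4-yl 3,4-bis(methoxymethoxy)-5-(3-methylbut-2-en-1-yl)benzoate
Conditions: DCC, DMAP (cat.), CH2Cl2, 0 °C to rt; filtered and used without chromatography
Reagents that add atoms: none
Why: Steglich esterification of the acidic 4-hydroxyl, the counterpart of the O-aroylation of an o-hydroxyaryl ketone; with C3 occupied the aroyl group cannot migrate to carbon and stays on oxygen.

Step 11
Reactants: 16 3-[2-(methoxymethoxy)acetyl]-6-methyl-5-(3-methylbut-2-en-1-yl)-2-oxo-2H-pyran-4-yl 3,4-bis(methoxymethoxy)-5-(3-methylbut-2-en-1-yl)benzoate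
Product: 17 1-[3,4-bis(methoxymethoxy)-5-(3-methylbut-2-en-1-yl)phenyl]-3-[4-hydroxy-6-methyl-5-(3-methylbut-2-en-1-yl)-2-oxo-2H-pyran-3-yl]-2-(methoxymethoxy)propane-1,3-dione
Conditions: LiN(SiMe3)2 (2.5 equiv), THF, −78 to −20 °C; AcOH quench
Reagents that add atoms: none
Why: Baker–Venkataraman rearrangement, in which the lithium enolate of the α-alkoxy ketone attacks the neighbouring aroyl ester through a six-membered transition state and the second equivalent of base stores the product as its dianion, as in the classical route to 3-alkoxyflavones from ω-alkoxy ketones.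

Step 12
Reactants: 17 1-[3,4-bis(methoxymethoxy)-5-(3-methylbut-2-en-1-yl)phenyl]-3-[4-hydroxy-6-methyl-5-(3-methylbut-2-en-1-yl)-2-oxo-2H-pyran-3-yl]-2-(methoxymethoxy)propane-1,3-dione
Product: 19 2-[3,4-bis(methoxymethoxy)-5-(3-methylbut-2-en-1-yl)phenyl]-3-(methoxymethoxy)-7-methyl-8-(3-methylbut-2-en-1-yl)-4H,5H-pyrano[4,3-b]pyran-4,5-dione, via pyran-4-yl tosylate 18 (not isolated)
Conditions: TsCl (1.2 equiv), Et3N (3 equiv), DMAP (cat.), CH2Cl2, 0 °C to rt
Reagents that add atoms: none
Why: Cyclodehydration of the Baker–Venkataraman diketone to the 4-pyranone, run under base so that the MOM acetals and the prenyl group beside the pyrone hydroxyl never meet acid: sulfonylation of the acidic 4-hydroxyl (as known for 4-hydroxy-2-pyrones) turns C4 into a vinylogous sulfonic anhydride carbon, and the enolate oxygen of the aryl ketone displaces tosylate there by intramolecular addition–elimination, six being the only ring size open to it.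

Step 13
Reactants: 19 2-[3,4-bis(methoxymethoxy)-5-(3-methylbut-2-en-1-yl)phenyl]-3-(methoxymethoxy)-7-methyl-8-(3-methylbut-2-en-1-yl)-4H,5H-pyrano[4,3-b]pyran-4,5-dione
Product: 21 2-[3,4-bis(methoxymethoxy)-5-(3-methylbut-2-en-1-yl)phenyl]-5,7-dihydroxy-3-(methoxymethoxy)-8-(3-methylbut-2-en-1-yl)-4H-chromen-4-one (3,3',4'-tri-O-MOM Broussonol D), via ring-opened keto ester 20 (not isolated)
Conditions: Mg(OMe)2 (6 equiv), MeOH, reflux, argon; cold 0.5 M HCl to pH 4
Reagents that add atoms: none
Why: Proposed new method: methoxide held on magnesium should add to the lactone carbonyl C5, the most electrophilic carbonyl of 19, and break C5–O6 to leave a methyl ester on C4a and the enolate of a methyl ketone on C8 (20); proton exchange in methanol gives access to the enolate at the terminal CH3 (the future C6), which attacks the ester in a Claisen (Dieckmann-type) condensation that forms C5–C6, expels methoxide and gives ring A after tautomerisation to the 5,7-diol. The closest known reaction type is the Mg(OMe)2- or alkoxide-induced opening and Claisen reclosure of 4-oxygenated 6-methyl-2-pyrones and 3-acyl-4-hydroxy-6-methyl-2-pyrones to phloroglucinol rings in biomimetic polyketide chemistry, which has not been shown for a 2-pyrone fused to a 3-alkoxy-2-aryl-4-pyranone. Ring A closes in the 6-(enolexo)-exo-trig mode, helped by the cis placement of ester and side chain on the C4a=C8a double bond, and no stereocentre is formed. The step needs chemoselectivity for C5 over C2, C7, C8a and C4: methoxide additions at C2, C7 or C8a are reversible and should only return 19, because the pyrone stage has a single hydroxyl for reclosure, whereas the C5 pathway ends in an irreversible aromatisation. Claisen attack on the ester is preferred to aldol attack on C4 because C4 is a vinylogous ester carbonyl, and magnesium chelation between the C4 oxygen and the ester activates the ester and then holds the product as its 5-oxido-4-keto chelate. The prenyl group must end on C8, which is already fixed because its carbon is bonded to C8a, the carbon that carries O1 of ring C.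

Step 14
Reactants: 21 3,3',4'-tri-O-MOM Broussonol D
Product: 22 Broussonol D, 3,5,7-trihydroxy-2-[3,4-dihydroxy-5-(3-methylbut-2-en-1-yl)phenyl]-8-(3-methylbut-2-en-1-yl)-4H-chromen-4-one
Conditions: 3 M aq. HCl (cat.), MeOH, 45 °C
Reagents that add atoms: none
Why: Acid-catalysed transacetalisation (methanolysis) of the three MOM ethers, a standard last step for prenylated flavonoids, kept below 50 °C so that the prenyl groups do not add to the neighbouring 7- and 4'-hydroxyls.

**Compound list**

1 | acetylacetone (pentane-2,4-dione) | CC(=O)CC(C)=O | starting material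
2 | prenyl bromide (1-bromo-3-methylbut-2-ene) | CC(C)=CCBr | starting material
3 | 3-(3-methylbut-2-en-1-yl)pentane-2,4-dione | CC(=O)C(CC=C(C)C)C(C)=O | intermediate
4 | 4-(3-methylbut-2-en-1-yl)-3,5-dioxohexanoic acid (racemic, enolisable) | CC(=O)C(CC=C(C)C)C(=O)CC(=O)O | intermediate
5 | 1-[4-(3-methylbut-2-en-1-yl)-3,5-dioxohexanoyl]imidazole (racemic, not isolated) | CC(=O)C(CC=C(C)C)C(=O)CC(=O)n1ccnc1 | intermediate
6 | 4-hydroxy-6-methyl-5-(3-methylbut-2-en-1-yl)-2H-pyran-2-one | Cc1oc(=O)cc(O)c1CC=C(C)C | intermediate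
7 | methyl glycolate | COC(=O)CO | starting material
8 | methyl 2-(methoxymethoxy)acetate | COCOCC(=O)OC | intermediate
9 | 2-(methoxymethoxy)acetic acid | COCOCC(=O)O | intermediate
10 | 6-methyl-5-(3-methylbut-2-en-1-yl)-2-oxo-2H-pyran-4-yl 2-(methoxymethoxy)acetate (not isolated) | COCOCC(=O)Oc1cc(=O)oc(C)c1CC=C(C)C | intermediate
11 | 4-hydroxy-3-[2-(methoxymethoxy)acetyl]-6-methyl-5-(3-methylbut-2-en-1-yl)-2H-pyran-2-one | COCOCC(=O)c1c(O)c(CC=C(C)C)c(C)oc1=O | intermediate
12 | 3-bromo-4,5-dihydroxybenzaldehyde | O=Cc1cc(O)c(O)c(Br)c1 | starting material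
13 | 3-bromo-4,5-bis(methoxymethoxy)benzaldehyde | COCOc1cc(C=O)cc(Br)c1OCOC | intermediate
14 | 3,4-bis(methoxymethoxy)-5-(3-methylbut-2-en-1-yl)benzaldehyde | COCOc1cc(C=O)cc(CC=C(C)C)c1OCOC | intermediate
15 | 3,4-bis(methoxymethoxy)-5-(3-methylbut-2-en-1-yl)benzoic acid | COCOc1cc(C(=O)O)cc(CC=C(C)C)c1OCOC | intermediate
16 | 3-[2-(methoxymethoxy)acetyl]-6-methyl-5-(3-methylbut-2-en-1-yl)-2-oxo-2H-pyran-4-yl 3,4-bis(methoxymethoxy)-5-(3-methylbut-2-en-1-yl)benzoate | COCOCC(=O)c1c(OC(=O)c2cc(OCOC)c(OCOC)c(CC=C(C)C)c2)c(CC=C(C)C)c(C)oc1=O | intermediate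
17 | 1-[3,4-bis(methoxymethoxy)-5-(3-methylbut-2-en-1-yl)phenyl]-3-[4-hydroxy-6-methyl-5-(3-methylbut-2-en-1-yl)-2-oxo-2H-pyran-3-yl]-2-(methoxymethoxy)propane-1,3-dione (racemic, enolisable) | COCOC(C(=O)c1cc(OCOC)c(OCOC)c(CC=C(C)C)c1)C(=O)c1c(O)c(CC=C(C)C)c(C)oc1=O | intermediate
18 | 4-O-tosylate of 17 (racemic, not isolated) | COCOC(C(=O)c1cc(OCOC)c(OCOC)c(CC=C(C)C)c1)C(=O)c1c(OS(=O)(=O)c2ccc(C)cc2)c(CC=C(C)C)c(C)oc1=O | intermediate
19 | 2-[3,4-bis(methoxymethoxy)-5-(3-methylbut-2-en-1-yl)phenyl]-3-(methoxymethoxy)-7-methyl-8-(3-methylbut-2-en-1-yl)-4H,5H-pyrano[4,3-b]pyran-4,5-dione | CC(C)=CCc1cc(-c2oc3c(CC=C(C)C)c(C)oc(=O)c3c(=O)c2OCOC)cc(OCOC)c1OCOC | intermediate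
20 | methyl 6-[3,4-bis(methoxymethoxy)-5-(3-methylbut-2-en-1-yl)phenyl]-5-(methoxymethoxy)-2-(6-methyl-2-oxohept-5-en-3-yl)-4-oxo-4H-pyran-3-carboxylate (racemic, not isolated) | COC(=O)c1c(C(CC=C(C)C)C(C)=O)oc(-c2cc(CC=C(C)C)c(OCOC)c(OCOC)c2)c(OCOC)c1=O | intermediate
21 | 3,3',4'-tri-O-MOM Broussonol D | CC(C)=CCc1cc(-c2oc3c(CC=C(C)C)c(O)cc(O)c3c(=O)c2OCOC)cc(OCOC)c1OCOC | intermediate
22 | Broussonol D | CC(C)=CCc1cc(-c2oc3c(CC=C(C)C)c(O)cc(O)c3c(=O)c2O)cc(O)c1O | target

**Step count**

Total: 14 steps. Longest linear sequence: 9 steps (steps 1, 2, 3, 6, 10, 11, 12, 13, 14).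

**Steps most likely to fail**

Step 13. The lactone may open without ring A closing, so that the material rests as the stabilised magnesium enolate of the keto ester. Methoxide may also cleave ring C by attack at C2 and release material that does not return. The fallback uses known chemistry and leaves the route at aldehyde 14. Purchased 2,4,6-trihydroxyacetophenone would be C-prenylated with 2 (aqueous KOH) to 1-[2,4,6-trihydroxy-3-(3-methylbut-2-en-1-yl)phenyl]ethanone F1. MOMCl and i-Pr2NEt would then cap the para hydroxyl and the less hindered ortho hydroxyl to give 1-[2-hydroxy-4,6-bis(methoxymethoxy)-3-(3-methylbut-2-en-1-yl)phenyl]ethanone F2, whose free hydroxyl sits beside the prenyl group. Claisen–Schmidt condensation of F2 with 14 (KOH, EtOH) would give the (E)-chalcone F3. Algar–Flynn–Oyamada oxidation (H2O2, NaOH, MeOH) would close ring C to the 3-hydroxy-5,7,3',4'-tetrakis(methoxymethoxy)-8,5'-diprenylflavone F4. The conditions of step 14 would then remove four MOM groups and return to the route at 22.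

Step 12. Sulfonylation may take place on the diketone enol on the side of the pyrone carbonyl, or the enolate may be chlorinated at carbon, so that the tosylate at O4 is not formed or is displaced intermolecularly. The fallback is an Allan–Robinson condensation that sets out from 11. Acid 15 would be converted with DCC into 3,4-bis(methoxymethoxy)-5-(3-methylbut-2-en-1-yl)benzoic anhydride F5. Heating 11 with F5 (2.2 equiv), Et3N and DMAP in toluene at 110 °C should bring about O-aroylation, acyl shift, aroylation of the diketone enol and ring closure with loss of aroate in one operation, returning to the route at 19.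

Step 8. Reductive elimination may occur at the tertiary allyl terminus and give the 1,1-dimethylallyl isomer, or transmetalation at the hindered ortho-alkoxy bromide may be slow enough for protodestannylation to take over. The fallback sets out from 13. Stille coupling with allyltributylstannane and Pd(PPh3)4, in which no regiochemical question arises, would give 3,4-bis(methoxymethoxy)-5-(prop-2-en-1-yl)benzaldehyde F6. Cross-metathesis of F6 with excess 2-methyl-2-butene and second-generation Grubbs catalyst in CH2Cl2 at 40 °C would turn the allyl group into prenyl and return to the route at 14.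

**Further compounds**

F1 | step 13 | 1-[2,4,6-trihydroxy-3-(3-methylbut-2-en-1-yl)phenyl]ethanone | CC(=O)c1c(O)cc(O)c(CC=C(C)C)c1O
F2 | step 13 | 1-[2-hydroxy-4,6-bis(methoxymethoxy)-3-(3-methylbut-2-en-1-yl)phenyl]ethanone | CC(=O)c1c(OCOC)cc(OCOC)c(CC=C(C)C)c1O
F3 | step 13 | (E)-3-[3,4-bis(methoxymethoxy)-5-(3-methylbut-2-en-1-yl)phenyl]-1-[2-hydroxy-4,6-bis(methoxymethoxy)-3-(3-methylbut-2-en-1-yl)phenyl]prop-2-en-1-one | COCOc1cc(OCOC)c(CC=C(C)C)c(O)c1C(=O)/C=C/c1cc(OCOC)c(OCOC)c(CC=C(C)C)c1
F4 | step 13 | 2-[3,4-bis(methoxymethoxy)-5-(3-methylbut-2-en-1-yl)phenyl]-3-hydroxy-5,7-bis(methoxymethoxy)-8-(3-methylbut-2-en-1-yl)-4H-chromen-4-one | COCOc1cc(OCOC)c2c(=O)c(O)c(-c3cc(OCOC)c(OCOC)c(CC=C(C)C)c3)oc2c1CC=C(C)C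
F5 | step 12 | 3,4-bis(methoxymethoxy)-5-(3-methylbut-2-en-1-yl)benzoic anhydride | COCOc1cc(C(=O)OC(=O)c2cc(OCOC)c(OCOC)c(CC=C(C)C)c2)cc(CC=C(C)C)c1OCOC
F6 | step 8 | 3,4-bis(methoxymethoxy)-5-(prop-2-en-1-yl)benzaldehyde | COCOc1cc(C=O)cc(CC=C)c1OCOC
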